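Chain numbering C1–C19 from the pentyl end is used for the target and for every intermediate.

## Analysis of the target

Target 19 is a 2,3,5-trisubstituted oxolane set into an unbranched C19 chain. The ring oxygen bridges C6 and C9; C6 carries the pentyl group C1–C5, C7 a free hydroxyl, C8 is a methylene, and C9 carries the exocyclic carbinol C10. C10 is esterified by a dodecanoyl group and continues as C11–C19, ending in the C18=C19 vinyl group. The four stereocentres are 6S, 7S, 9R and 10R: pentyl and hydroxyl are cis on the ring (a threo C6/C7 pair), the carbon substituents at C6 and C9 are trans across the ring oxygen, and C9/C10 are threo. The two secondary oxygens O7 and O10 must be told apart, because only O10 is acylated; once the ester is present, strong hydride donors and strong bases are excluded. The monosubstituted alkene rules out late hydrogenation, hydroboration or olefin metathesis. The hard parts are the 2,5-trans relation across the ring oxygen and the exocyclic centre C10. The plan rests on one feature: the ring O–C6–C7–C8–C9 with an oxygenated carbon C10 on C9 is the one-atom-contracted form of the six-membered enol ether O–C6–C7–C8–C9=C10, the dihydropyran 10, which an Achmatowicz pyranone holding C6 and C7 delivers directly.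

## Retrosynthetic reasoning

19 from 18. The last bond cut is O7–Si. O7 stays silylated from the moment the hydroxyl exists, so that O10 is the only free hydroxyl when the acyl group arrives. A fluoride-labile group is used because its removal spares ester and alkene. The tert-butyldiphenylsilyl group is chosen because it must survive strong acid twice on the way, and its bulk helps the facial bias of the key step.

18 from 16 and 17. The acyl–O10 bond is cut. This keeps the C12 acyl chain out of all earlier steps and asks only for acylation of a single secondary alcohol.

16 from 13 and 15 (made from 14). The C10–C11 bond is cut. Cutting here, and not at C9–C10, leaves C9 to the ring-forming step and gives the aldehyde 13, whose α-oxygen is the ring oxygen. The forward addition has to run through a five-membered magnesium chelate between ring oxygen and carbonyl oxygen, so that C11 enters from the side of the C9 hydrogen and C10 comes out R (threo). The C11–C19 chain arrives with its alkene in place.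

13 from 12. This is only a change of oxidation-level label: the aldehyde is unmasked from the dimethyl acetal that the key step produces.

12 from 10 (through 11). The O–C9 bond of the oxolane is cut and the oxygen is put back on C10, which turns C9=C10 into an enol ether inside a six-membered ring. This is the central disconnection: it trades a ring with three stereocentres for a ring with two adjacent ones that are easy to set in a chair. The forward reaction must place an electrophile on C9 from the face opposite pentyl and silyloxy, and then let the ring oxygen displace it with inversion; together these create the ring, the O–C9 bond and the C9 stereocentre.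

10 from 9, 8 and 7. The C9=C10 double bond is traced back to the mixed methyl acetal 9, which loses its methoxy group from C10. The silyl ether goes back to alcohol 8. The C7–H bond goes back to ketone 7, where an equatorial hydride delivery sets the hydroxyl cis to pentyl.

7 from 6 and 5. The two hydrogens on C8 and C9 are removed to give the enone 6. Saturation comes before the ketone reduction so that the bulky hydride meets a true chair. The methoxy group of 6 goes back to the hemiacetal 5; it is needed to keep C10 from being reduced, and the same group later becomes the leaving group on the way to 10.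

5 from 4. The pyranone 5 is the Achmatowicz product of the furyl carbinol 4. The carbinol oxygen becomes the ring oxygen, the carbinol carbon becomes C6, and the four furan carbons become C7–C10.

4 from 3, and 3 from 1 and 2. The C6–H bond is made by asymmetric transfer hydrogenation of the furyl ketone 3, which sets the only stereocentre that is not substrate-controlled. The C6–C7 bond is made by acylating furan 1 at its α-position with the anhydride 2.

## Alternatives that were turned down

Alternative 1: The C5–C6 and O–C7 bonds are cut together. C1–C5 then arrive as pentanal A3, and the ring is the enol ether (1R)-1-[(2R)-2,3-dihydrofuran-2-yl]dec-9-en-1-yl dodecanoate A2, which already carries C9, C10 and the ester.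
- Forward key step: a Paternò–Büchi photocycloaddition of excited A3 across the C6=C7 bond of A2 gives the cis-fused oxetane A1.
- For it: the C5–C6 bond and both C6 and C7 are set in one step, cis by the ring fusion. Approach anti to the C9 side chain would give the 2,5-trans relation. The usual regiochemistry for 2,3-dihydrofurans puts the carbonyl carbon on the oxygen-bearing alkene carbon, as required.
- Against: excited A3 has γ-hydrogens and fragments by Norrish γ-hydrogen abstraction, and the C18=C19 alkene is a second reaction partner. A2 is not simpler than the target, since C9 and C10 must be set beforehand by a separate asymmetric sequence. After the key step the oxetane of A1 must be opened reductively at the unactivated C5–O bond, next to a fully substituted carbon, while an ester is present; hydride donors able to open oxetanes reduce the ester and do not clearly choose between the two oxetane carbons.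
- Comparison: it is shorter on paper after its key step, but it has two weak steps and no evident rescue. The chosen route has a single risky step with a stepwise rescue and ground-state chemistry elsewhere.

Alternative 2: C5–C10 are taken from D-glucose A6, with sugar C1–C6 of A6 becoming C10–C5. The ring O–C6 bond is cut.
- Forward key step: the 3-deoxy sugar with C6 extended by butyl is carried to the 1,2-acetonide 5-mesylate A5. In acidic methanol the acetonide of A5 opens to the dimethyl acetal and the O2 hydroxyl displaces the mesylate at sugar C5 with inversion, closing the oxolane A4.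
- For it: C7 and C9 come from the chiral pool and C6 from a clean SN2 inversion. On certainty of the ring stereocentres, and of C9 in particular, this alternative is stronger than the chosen route, which depends on facial selectivity.
- Against: reaching A5 from A6 needs a radical deoxygenation at sugar C3 (Bu3SnH), selective release and activation of the 5,6-diol, a cuprate chain extension (Bu2CuLi) and mesylation. The cyclisation is a displacement at a secondary carbon flanked by an alkyl chain and competes with formation of methyl furanosides. A4 has a free O7 hydroxyl and must be silylated before the route can continue.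
- Comparison: the overall length is about the same as the chosen route. The chosen route offers in its place a catalytic asymmetric entry that gives either enantiomer and any C1–C5 chain, no tin reagent, the O7 protecting group already in place, and ring and stereocentre formed in one operation.

Alternative 3: The C8=C9 bond is cut. An ester joining a C5–C8 alcohol fragment to a C9–C19 acid fragment is methylenated (Cp2TiMe2) to the acyclic enol ether A8.
- Forward key step: ring-closing enol ether–olefin metathesis of A8 with RuCl2(=CHPh)(H2IMes)(PCy3), the second-generation Grubbs catalyst, gives the 2,3-dihydrofuran A7.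
- For it: it is convergent, and C6, C7 and C10 are all set before ring closure by independent methods. On C10 it is stronger than the chosen route, which relies on chelation control.
- Against: the C18=C19 vinyl group of A8 is a better metathesis substrate than the 1,1-disubstituted enol ether, so it would have to be masked. A7 is a 3-alkoxy-2,3-dihydrofuran and loses the C7 oxygen easily to give a furan. C9 must then be set by adding hydrogen to C8=C9 from the face that carries pentyl and the C7 oxygen, the hindered one; this calls for a hydroxyl-directed hydrogenation that the terminal alkene does not survive. Two different protecting groups are needed.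
- Comparison: the chosen route needs one protecting group, never conflicts with the terminal alkene, and sets C9 in the ring-forming step itself.

Key step: step 9

Remarks on the chemistry:
- Compounds 5–9 and 11 are mixtures at the anomeric carbon C10. This centre has no descriptor in their SMILES because it becomes sp2 in 10 and an acetal carbon without stereochemistry in 12.
- The thallium in 11 is drawn with two nitrate ligands, its simplest formulation.

## Route

Step 1
Reactants: 1 furan; 2 hexanoic anhydride
Product: 3 1-(furan-2-yl)hexan-1-one
Conditions: BF3·OEt2 (10 mol %), furan (3 equiv) as solvent, 0 °C → rt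
Reagents that add atoms: none
Why: Friedel–Crafts acylation; the BF3-activated anhydride attacks furan at its most nucleophilic α-position, and catalytic Lewis acid with excess furan limits polymerisation of the heterocycle.

Step 2
Reactants: 3 1-(furan-2-yl)hexan-1-one
Product: 4 (1S)-1-(furan-2-yl)hexan-1-ol
Conditions: RuCl[(S,S)-TsDPEN](p-cymene) (1 mol %), HCO2H/Et3N (5:2), rt
Reagents that add atoms: none
Why: Noyori asymmetric transfer hydrogenation of an aryl alkyl ketone; the furan ring plays the part of the aryl group in the six-membered hydride-transfer transition state, so the (S,S)-catalyst should give the (S)-carbinol, which becomes C6.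

Step 3
Reactants: 4 (1S)-1-(furan-2-yl)hexan-1-ol
Product: 5 (2S)-6-hydroxy-2-pentyl-2H-pyran-3(6H)-one
Conditions: NBS, NaHCO3, THF/H2O (4:1), 0 °C
Reagents that add atoms: water, O
Why: Achmatowicz rearrangement: NBS in water oxidises the furan to the ring-opened cis-enedione, whose aldehyde is captured by the carbinol oxygen to give the pyranone hemiacetal. The C6 stereocentre is not involved, and the four furan carbons become C7–C10.

Step 4
Reactants: 5 (2S)-6-hydroxy-2-pentyl-2H-pyran-3(6H)-one
Product: 6 (2S)-6-methoxy-2-pentyl-2H-pyran-3(6H)-one
Conditions: HC(OMe)3, BF3·OEt2 (cat.), Et2O, 0 °C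
Reagents that add atoms: trimethyl orthoformate, COC(OC)OC
Why: Acid-catalysed acetalisation of the hemiacetal through the ring oxocarbenium ion, driven by the orthoester. The methyl acetal shields C10 from hydride in step 6 and later serves as the leaving group; its configuration (mainly trans to pentyl) is of no consequence.

Step 5
Reactants: 6 (2S)-6-methoxy-2-pentyl-2H-pyran-3(6H)-one
Product: 7 (2S)-6-methoxy-2-pentyloxan-3-one
Conditions: H2 (1 atm), Pd/C (10 wt %), EtOAc, rt
Reagents that add atoms: none
Why: Heterogeneous catalytic hydrogenation of the enone C8=C9 bond, which in a neutral solvent is faster than hydrogenolysis of the acetal. It converts the half-chair enone into a chair ketone with equatorial pentyl, as step 6 needs.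

Step 6
Reactants: 7 (2S)-6-methoxy-2-pentyloxan-3-one
Product: 8 (2S,3S)-6-methoxy-2-pentyloxan-3-ol
Conditions: LiBH(s-Bu)3, THF, −78 °C; then aq. NH4Cl
Reagents that add atoms: none
Why: Diastereoselective ketone reduction: the bulky trialkylborohydride approaches the C7 carbonyl along the equatorial trajectory of the chair with equatorial pentyl and gives the axial alcohol, cis to pentyl (7S), the usual outcome for 2-alkyloxan-3-ones. The acetal is inert to hydride.

Step 7
Reactants: 8 (2S,3S)-6-methoxy-2-pentyloxan-3-ol
Product: 9 tert-butyl{[(2S,3S)-6-methoxy-2-pentyloxan-3-yl]oxy}diphenylsilane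
Conditions: TBDPSCl, imidazole, DMAP (cat.), DMF, 40 °C
Reagents that add atoms: tert-butyl(chloro)diphenylsilane, CC(C)(C)[Si](Cl)(c1ccccc1)c1ccccc1
Why: Silylation of a secondary alcohol with nucleophilic catalysis. The TBDPS ether is chosen because it should withstand the nitric acid of step 9 and the aqueous acid of step 10, and its bulk reinforces the facial bias in step 9.

Step 8
Reactants: 9 tert-butyl{[(2S,3S)-6-methoxy-2-pentyloxan-3-yl]oxy}diphenylsilane
Product: 10 tert-butyl{[(2S,3S)-2-pentyl-3,4-dihydro-2H-pyran-3-yl]oxy}diphenylsilane
Conditions: Me3SiOTf, i-Pr2NEt, CH2Cl2, 0 °C → rt; chromatography on Et3N-treated silica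
Reagents that add atoms: none
Why: Silyl triflate/hindered amine conversion of an acetal into an enol ether: Me3SiOTf ionises the exocyclic C10–OMe bond to the ring oxocarbenium ion and the amine removes a C9 proton. Both anomers converge and no stereocentre is touched.

Step 9
Reactants: 10 tert-butyl{[(2S,3S)-2-pentyl-3,4-dihydro-2H-pyran-3-yl]oxy}diphenylsilane
Product: 12 tert-butyl{[(2S,3S,5R)-5-(dimethoxymethyl)-2-pentyloxolan-3-yl]oxy}diphenylsilane, via oxythallation adduct 11 (not isolated)
Conditions: Tl(NO3)3·3H2O (1.1 equiv), MeOH, −30 → 0 °C; then solid NaHCO3
Reagents that add atoms: methanol, CO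
Why: Thallium trinitrate is a soft electrophile that adds to C9, the nucleophilic β-carbon of the enol ether of 10, while methanol caps the C10 oxocarbenium ion, giving the 2-methoxy-3-thallio-oxane 11 (oxythallation). Attack should take place on the ring face opposite the cis C6 pentyl and C7 silyloxy groups, because the pseudoaxial silyloxy group stands 1,3 to C9 and blocks its own face; this puts the C9–Tl bond equatorial in the chair that keeps pentyl equatorial. In that chair the ring O–C10 bond is antiperiplanar to C9–Tl, so the ring oxygen displaces monovalent thallium from C9 from the rear through a three-centre oxonium transition state. The oxolane is thus closed by a 1,2-shift of the ring oxygen from C10 to C9, formally a 3-exo-tet attack of oxygen on C9 followed by cleavage of the old O–C10 bond, which forms the O–C9 bond and contracts the six-membered ring by one atom. The C10 methoxycarbenium ion set free is trapped by methanol as the dimethyl acetal. The closest known reaction type is the ring contraction of 3,4-dihydro-2H-pyran and of glycals to 2-(dialkoxymethyl)oxolanes by trivalent thallium or trivalent iodine reagents; its stereochemical course is that of the nitrous acid deamination of 2-amino-2-deoxyglucose to a 2,5-anhydrohexose. The new stereocentre C9 (R) is fixed by two linked events, addition anti to the C6/C7 substituents and stereospecific inversion, and so comes out trans to pentyl across the ring oxygen. The step needs regioselectivity (electrophile at C9, secured by the polarisation of the enol ether), facial selectivity (secured by the axial silyloxy group and the pentyl chain) and chemoselectivity (no other nucleophilic alkene is present, and the TBDPS ether resists the nitric acid released).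

Step 10
Reactants: 12 tert-butyl{[(2S,3S,5R)-5-(dimethoxymethyl)-2-pentyloxolan-3-yl]oxy}diphenylsilane
Product: 13 (2R,4S,5S)-4-{[tert-butyl(diphenyl)silyl]oxy}-5-pentyloxolane-2-carbaldehyde
Conditions: CF3CO2H/H2O/CHCl3 (1:1:4), 0 °C; used crude after azeotropic drying
Reagents that add atoms: water, O
Why: Acid-catalysed acetal hydrolysis; the α-oxygen makes the acetal slow to ionise, so aqueous CF3CO2H is used, which the TBDPS ether tolerates. At 0 °C the α-alkoxy aldehyde should keep its C9 configuration.

Step 11
Reactants: 13 (2R,4S,5S)-4-{[tert-butyl(diphenyl)silyl]oxy}-5-pentyloxolane-2-carbaldehyde; 14 9-bromonon-1-ene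
Product: 16 (1R)-1-[(2R,4S,5S)-4-{[tert-butyl(diphenyl)silyl]oxy}-5-pentyloxolan-2-yl]dec-9-en-1-ol, via non-8-en-1-ylmagnesium bromide 15 (not isolated)
Conditions: 14, Mg turnings, Et2O, rt; separately 13, MgBr2·OEt2, CH2Cl2, −78 °C, then the Grignard solution, −78 → −40 °C; aq. NH4Cl
Reagents that add atoms: none
Why: Grignard addition under Cram chelate control: MgBr2 ties the ring oxygen and the carbonyl oxygen into a five-membered chelate in weakly coordinating solvent, and the nucleophile enters from the side of the C9 hydrogen, away from C8, which gives the 9,10-threo carbinol (10R). The isolated alkene and the silyl ether are inert.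

Step 12
Reactants: 16 (1R)-1-[(2R,4S,5S)-4-{[tert-butyl(diphenyl)silyl]oxy}-5-pentyloxolan-2-yl]dec-9-en-1-ol; 17 dodecanoyl chloride
Product: 18 (1R)-1-[(2R,4S,5S)-4-{[tert-butyl(diphenyl)silyl]oxy}-5-pentyloxolan-2-yl]dec-9-en-1-yl dodecanoate
Conditions: Et3N, DMAP (cat.), CH2Cl2, 0 °C → rt
Reagents that add atoms: none
Why: DMAP-catalysed acylation of the only free hydroxyl through the acylpyridinium ion; C10 is not touched.

Step 13
Reactants: 18 (1R)-1-[(2R,4S,5S)-4-{[tert-butyl(diphenyl)silyl]oxy}-5-pentyloxolan-2-yl]dec-9-en-1-yl dodecanoate
Product: 19 (1R)-1-[(2R,4S,5S)-4-hydroxy-5-pentyloxolan-2-yl]dec-9-en-1-yl dodecanoate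
Conditions: HF·pyridine, pyridine, THF, 0 °C → rt
Reagents that add atoms: none
Why: Fluoride-induced desilylation under buffered, non-basic conditions that leave ester and alkene alone. The freed O7 hydroxyl is trans to the C9 side chain on the ring, so acyl migration from O10 is not expected.

## Compound list

1 | furan | c1ccoc1 | starting material
2 | hexanoic anhydride | CCCCCC(=O)OC(=O)CCCCC | starting material
3 | 1-(furan-2-yl)hexan-1-one | CCCCCC(=O)c1ccco1 | intermediate
4 | (1S)-1-(furan-2-yl)hexan-1-ol | CCCCC[C@H](O)c1ccco1 | intermediate
5 | (2S)-6-hydroxy-2-pentyl-2H-pyran-3(6H)-one, anomeric mixture | OC1C=CC(=O)[C@H](CCCCC)O1 | intermediate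
6 | (2S)-6-methoxy-2-pentyl-2H-pyran-3(6H)-one, anomeric mixture | COC1C=CC(=O)[C@H](CCCCC)O1 | intermediate
7 | (2S)-6-methoxy-2-pentyloxan-3-one, anomeric mixture | COC1CCC(=O)[C@H](CCCCC)O1 | intermediate
8 | (2S,3S)-6-methoxy-2-pentyloxan-3-ol, anomeric mixture, pentyl and hydroxyl cis | COC1CC[C@H](O)[C@H](CCCCC)O1 | intermediate
9 | tert-butyl{[(2S,3S)-6-methoxy-2-pentyloxan-3-yl]oxy}diphenylsilane, anomeric mixture | COC1CC[C@H](O[Si](c2ccccc2)(c2ccccc2)C(C)(C)C)[C@H](CCCCC)O1 | intermediate
10 | tert-butyl{[(2S,3S)-2-pentyl-3,4-dihydro-2H-pyran-3-yl]oxy}diphenylsilane | C1=CC[C@H](O[Si](c2ccccc2)(c2ccccc2)C(C)(C)C)[C@H](CCCCC)O1 | intermediate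
11 | [(3S,5S,6S)-5-{[tert-butyl(diphenyl)silyl]oxy}-2-methoxy-6-pentyloxan-3-yl]thallium dinitrate, thallium trans to pentyl and silyloxy | COC1[C@@H]([Tl](O[N+](=O)[O-])O[N+](=O)[O-])C[C@H](O[Si](c2ccccc2)(c2ccccc2)C(C)(C)C)[C@H](CCCCC)O1 | intermediate (not isolated)
12 | tert-butyl{[(2S,3S,5R)-5-(dimethoxymethyl)-2-pentyloxolan-3-yl]oxy}diphenylsilane | COC(OC)[C@H]1C[C@H](O[Si](c2ccccc2)(c2ccccc2)C(C)(C)C)[C@H](CCCCC)O1 | intermediate
13 | (2R,4S,5S)-4-{[tert-butyl(diphenyl)silyl]oxy}-5-pentyloxolane-2-carbaldehyde | O=C[C@H]1C[C@H](O[Si](c2ccccc2)(c2ccccc2)C(C)(C)C)[C@H](CCCCC)O1 | intermediate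
14 | 9-bromonon-1-ene | C=CCCCCCCCBr | starting material
15 | non-8-en-1-ylmagnesium bromide | C=CCCCCCCC[Mg]Br | intermediate (not isolated)
16 | (1R)-1-[(2R,4S,5S)-4-{[tert-butyl(diphenyl)silyl]oxy}-5-pentyloxolan-2-yl]dec-9-en-1-ol | C=CCCCCCCC[C@@H](O)[C@H]1C[C@H](O[Si](c2ccccc2)(c2ccccc2)C(C)(C)C)[C@H](CCCCC)O1 | intermediate
17 | dodecanoyl chloride | CCCCCCCCCCCC(Cl)=O | starting material
18 | (1R)-1-[(2R,4S,5S)-4-{[tert-butyl(diphenyl)silyl]oxy}-5-pentyloxolan-2-yl]dec-9-en-1-yl dodecanoate | C=CCCCCCCC[C@@H](OC(=O)CCCCCCCCCCC)[C@H]1C[C@H](O[Si](c2ccccc2)(c2ccccc2)C(C)(C)C)[C@H](CCCCC)O1 | intermediate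
19 | (1R)-1-[(2R,4S,5S)-4-hydroxy-5-pentyloxolan-2-yl]dec-9-en-1-yl dodecanoate | C=CCCCCCCC[C@@H](OC(=O)CCCCCCCCCCC)[C@H]1C[C@H](O)[C@H](CCCCC)O1 | target

## Step count and least certain steps

Total: 13 steps. Longest linear sequence: 13 steps, from furan 1 to 19; the Grignard reagent 15 is made within step 11.

**Step 9 (key step).** Three processes may interfere.
- Facial discrimination may be incomplete, because the allylic carbon C8 is unsubstituted and only the homoallylic silyloxy group and the pentyl chain steer the electrophile. Attack on the wrong face leads, after the same stereospecific shift, to the 2,5-cis ring.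
- Solvent may intercept the organothallium adduct at C9 from a conformer with an axial C–Tl bond, giving dimethoxylation without ring contraction.
- The nitric acid released may add methanol to unreacted enol ether, which returns material to the level of 9; this can be recycled through step 8.

Fallback, from 10 back to 12, with the electrophilic addition separated from the oxygen shift. Compound 10 is epoxidised with dimethyldioxirane in acetone/CH2Cl2 at 0 °C, a neutral oxidant with the same facial preference. This gives the 1,2-anhydro compound tert-butyl{[(1R,3S,4S,6S)-3-pentyl-2,7-dioxabicyclo[4.1.0]heptan-4-yl]oxy}diphenylsilane F1. Methanol opens F1 at C10 to (3S,5S,6S)-5-{[tert-butyl(diphenyl)silyl]oxy}-2-methoxy-6-pentyloxan-3-ol F2, from which any C9 epimer can be removed by chromatography. Tf2O and pyridine in CH2Cl2 at −20 °C convert F2 into the triflate (3S,5S,6S)-5-{[tert-butyl(diphenyl)silyl]oxy}-2-methoxy-6-pentyloxan-3-yl trifluoromethanesulfonate F3. On warming F3 in methanol buffered with 2,6-lutidine, the equatorial triflate is displaced by the antiperiplanar ring oxygen with inversion, as in the solvolytic ring contraction of pyranoside 2-sulfonates, and the methoxycarbenium ion is trapped to give 12.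

**Step 11.** The chelate may not fully control the facial course, so that the 10S epimer forms beside 16. The basic reagent may also enolise the aldehyde and erode C9.

Fallback, from 13 to 18. The addition is run as described and the C10 epimers are separated. Alcohol 16 goes on through step 12. The epimer (1S)-1-[(2R,4S,5S)-4-{[tert-butyl(diphenyl)silyl]oxy}-5-pentyloxolan-2-yl]dec-9-en-1-ol F4 is esterified with dodecanoic acid under Mitsunobu conditions (PPh3, diisopropyl azodicarboxylate, THF, 0 °C → rt). This inverts C10 of F4 and gives the same ester 18, so both epimers converge.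

**Step 8.** Ionisation may take place at the ring C–O bond instead of the exocyclic one, which opens the ring to an acyclic enol ether. The elimination may also stall, or the acid-sensitive product may add nucleophiles on work-up.

Fallback, from 9 to 10. The methyl acetal is hydrolysed (AcOH/H2O/THF, 50 °C; the TBDPS ether is stable) to the lactol (5S,6S)-5-{[tert-butyl(diphenyl)silyl]oxy}-6-pentyloxan-2-ol F5. F5 is dehydrated through its anomeric mesylate (MsCl, Et3N, CH2Cl2, 0 °C → reflux) to 10, the usual lactol-to-dihydropyran elimination.

**Step 10.** Hydrolysis of the α-alkoxy acetal may be slow, and forcing it with more acid or heat invites epimerisation at C9 through the enol, or loss of the silyl group.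

Fallback, from 12 to 13, without Brønsted acid. Et3SiOTf and 2,4,6-collidine in CH2Cl2 at 0 °C convert the acetal into the collidinium salt 1-{[(2R,4S,5S)-4-{[tert-butyl(diphenyl)silyl]oxy}-5-pentyloxolan-2-yl](methoxy)methyl}-2,4,6-trimethylpyridin-1-ium trifluoromethanesulfonate F6. Water added to the same flask decomposes F6 at neutral pH to aldehyde 13.

## Further compounds

F1 | step 9 | tert-butyl{[(1R,3S,4S,6S)-3-pentyl-2,7-dioxabicyclo[4.1.0]heptan-4-yl]oxy}diphenylsilane | O1[C@H]2[C@@H]1C[C@H](O[Si](c3ccccc3)(c3ccccc3)C(C)(C)C)[C@H](CCCCC)O2
F2 | step 9 | (3S,5S,6S)-5-{[tert-butyl(diphenyl)silyl]oxy}-2-methoxy-6-pentyloxan-3-ol | COC1[C@@H](O)C[C@H](O[Si](c2ccccc2)(c2ccccc2)C(C)(C)C)[C@H](CCCCC)O1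
F3 | step 9 | (3S,5S,6S)-5-{[tert-butyl(diphenyl)silyl]oxy}-2-methoxy-6-pentyloxan-3-yl trifluoromethanesulfonate | COC1[C@@H](OS(=O)(=O)C(F)(F)F)C[C@H](O[Si](c2ccccc2)(c2ccccc2)C(C)(C)C)[C@H](CCCCC)O1
F4 | step 11 | (1S)-1-[(2R,4S,5S)-4-{[tert-butyl(diphenyl)silyl]oxy}-5-pentyloxolan-2-yl]dec-9-en-1-ol | C=CCCCCCCC[C@H](O)[C@H]1C[C@H](O[Si](c2ccccc2)(c2ccccc2)C(C)(C)C)[C@H](CCCCC)O1
F5 | step 8 | (5S,6S)-5-{[tert-butyl(diphenyl)silyl]oxy}-6-pentyloxan-2-ol | OC1CC[C@H](O[Si](c2ccccc2)(c2ccccc2)C(C)(C)C)[C@H](CCCCC)O1
F6 | step 10 | 1-{[(2R,4S,5S)-4-{[tert-butyl(diphenyl)silyl]oxy}-5-pentyloxolan-2-yl](methoxy)methyl}-2,4,6-trimethylpyridin-1-ium trifluoromethanesulfonate | COC([n+]1c(C)cc(C)cc1C)[C@H]1C[C@H](O[Si](c2ccccc2)(c2ccccc2)C(C)(C)C)[C@H](CCCCC)O1.[O-]S(=O)(=O)C(F)(F)F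
A1 | alternative 1 | (1R)-1-(7-butyl-2,6-dioxabicyclo[3.2.0]heptan-3-yl)dec-9-en-1-yl dodecanoate | C=CCCCCCCC[C@@H](OC(=O)CCCCCCCCCCC)[C@H]1C[C@@H]2O[C@@H](CCCC)[C@@H]2O1
A2 | alternative 1 | (1R)-1-[(2R)-2,3-dihydrofuran-2-yl]dec-9-en-1-yl dodecanoate | C=CCCCCCCC[C@@H](OC(=O)CCCCCCCCCCC)[C@H]1CC=CO1
A3 | alternative 1 | pentanal | CCCCC=O
A4 | alternative 2 | (2S,3S,5R)-5-(dimethoxymethyl)-2-pentyltetrahydrofuran-3-ol | COC(OC)[C@H]1C[C@H](O)[C@H](CCCCC)O1
A5 | alternative 2 | 3,6,7,8,9,10-hexadeoxy-1,2-O-isopropylidene-5-O-methanesulfonyl-α-D-ribo-decofuranose | CCCCC[C@@H](OS(C)(=O)=O)[C@@H]1C[C@H]2OC(C)(C)O[C@H]2O1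
A6 | alternative 2 | D-glucose (pyranose form) | OC[C@H]1OC(O)[C@H](O)[C@@H](O)[C@@H]1O
A7 | alternative 3 | (2S,3S)-5-[(1R)-1-(tert-butyldimethylsilyloxy)dec-9-en-1-yl]-3-(methoxymethoxy)-2-pentyl-2,3-dihydrofuran | C=CCCCCCCC[C@@H](O[Si](C)(C)C(C)(C)C)C1=C[C@H](OCOC)[C@H](CCCCC)O1
A8 | alternative 3 | tert-butyl{[(3R)-2-{[(3S,4S)-3-(methoxymethoxy)non-1-en-4-yl]oxy}dodeca-1,11-dien-3-yl]oxy}dimethylsilane | C=CCCCCCCC[C@@H](O[Si](C)(C)C(C)(C)C)C(=C)O[C@@H](CCCCC)[C@@H](OCOC)C=C
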